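**Retrosynthetic overview**
1. C9–C11: sp3–sp2 Negishi coupling of a decalin enol triflate with a C6 (E)-enoate zinc reagent. The zinc reagent comes from 4-bromobut-1-yne by carboalumination and acylation.
2. Ring B: one-carbon ring expansion of a hydrindenone cyclopentanone by diazoethane insertion (1,2-shift of C7, loss of N2). This brings in C8 with its methyl group and leaves a C9 oxygen that can only enolise toward C8.
3. C4 and C5: dissolving-metal reductive methylation of the C4=C5 enoate, run after the expansion so that a trans-decalin forms.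
4. Ring A and C10: a new copper-hydride reductive Horner–Wadsworth–Emmons desymmetrisation of a 2,2-disubstituted cyclopentane-1,3-dione.
5. Ring order: the purchased cyclopentane ring first, then ring A (six-membered), then ring B by five-to-six expansion.

Assumption: C1–C20 are labdane numbers of the target, and the ligand enantiomer in step 3 is chosen to give the (7aS) series (the first run shows the sense of induction).

**Step 1**
Reactants: 1 2-methylcyclopentane-1,3-dione; 2 acrolein
Product: 3 3-(1-methyl-2,5-dioxocyclopentyl)propanal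
Conditions: H2O, rt, 16 h
Reagents that add atoms: none
Why: Michael addition; the acidic cyclic 1,3-dione adds through carbon to acrolein in water without added base and builds the quaternary, still prochiral C10.

**Step 2**
Reactants: 3 3-(1-methyl-2,5-dioxocyclopentyl)propanal
Product: 4 methyl 2-(dimethoxyphosphoryl)-5-(1-methyl-2,5-dioxocyclopentyl)pent-2-enoate (E/Z mixture)
Conditions: (MeO)2P(O)CH2CO2Me, TiCl4, N-methylmorpholine, THF, 0 °C → rt
Reagents that add atoms: trimethyl phosphonoacetate, COC(=O)CP(=O)(OC)OC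
Why: Knoevenagel condensation under TiCl4/amine activation occurs only at the aldehyde because both ketones are neopentyl-type, and the alkene geometry does not matter for step 3.

**Step 3**
Reactants: 4 methyl 2-(dimethoxyphosphoryl)-5-(1-methyl-2,5-dioxocyclopentyl)pent-2-enoate
Product: 5 methyl (7aS)-7a-methyl-1-oxo-2,3,5,6,7,7a-hexahydro-1H-indene-4-carboxylate
Conditions: Cu(OAc)2·H2O (5 mol %), DTBM-SEGPHOS (5.5 mol %, enantiomer giving (7aS)-5), (EtO)2MeSiH (1.5 equiv), toluene, −40 °C → rt
Reagents that add atoms: none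
Why: Proposed new method: enantioselective copper-hydride-triggered reductive Horner–Wadsworth–Emmons desymmetrisation; the ligated CuH delivers hydride to C3 of the doubly activated alkene faster than to the hindered ketones, the ligand-bound copper phosphonoenolate adds through a closed transition state to one of the two enantiotopic carbonyls, the copper aldolate collapses irreversibly through the oxaphosphetane to the C4=C5 enoate (so no retro-aldol erosion), and the copper dimethyl phosphate is returned to CuH by the silane just as Cu(OAc)2 is; the closest known reaction types are the copper-hydride reductive aldol cyclisation of enoate-diones and the Michael-initiated intramolecular HWE reaction of 2-phosphonoacrylates; ring A is closed and C10, the only stereocentre left, is set here.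

**Step 4**
Reactants: 5 methyl (7aS)-7a-methyl-1-oxo-2,3,5,6,7,7a-hexahydro-1H-indene-4-carboxylate; 6 N-ethyl-N-nitrosourea
Product: 9 methyl (4aS)-5-[(tert-butyldimethylsilyl)oxy]-4a,6-dimethyl-2,3,4,4a,7,8-hexahydronaphthalene-1-carboxylate, via diazoethane 7 (not isolated), via ring-expanded ketone 8 (not isolated)
Conditions: 6, KOH, Et2O/H2O, 0 °C (ethereal 7 decanted, dried over KOH); 5, Sc(OTf)3 (10 mol %), CH2Cl2, −78 → 0 °C; then Et3N, TBSOTf, 0 °C → rt
Reagents that add atoms: tert-butyldimethylsilyl triflate, CC(C)(C)[Si](C)(C)OS(=O)(=O)C(F)(F)F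
Why: Lewis-acid-catalysed diazoalkane homologation of a ketone (Tiffeneau–Demjanov-type 1,2-shift); 7 adds to the only ketone, the unhindered C7 methylene migrates rather than quaternary C10 with loss of N2 (as in the D-homoannulation of 17-oxo steroids), ketone 8 is too hindered for a second insertion, and soft enolisation can only go toward C8, which erases the C8 epimers and masks C9 for step 5.

**Step 5**
Reactants: 9 methyl (4aS)-5-[(tert-butyldimethylsilyl)oxy]-4a,6-dimethyl-2,3,4,4a,7,8-hexahydronaphthalene-1-carboxylate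
Product: 11 methyl (1S,4aS,8aR)-5-[(tert-butyldimethylsilyl)oxy]-1,4a,6-trimethyl-1,2,3,4,4a,7,8,8a-octahydronaphthalene-1-carboxylate, via lithium enolate 10 (not isolated)
Conditions: Li (2.2 equiv), t-BuOH (1.0 equiv), NH3/THF, −78 °C; then MeI, −78 → −33 °C
Reagents that add atoms: iodomethane, CI
Why: Birch-type dissolving-metal reductive alkylation of an α,β-unsaturated ester; C5 is protonated on the α face opposite the angular methyl to give the trans-decalin enolate, MeI then attacks the exocyclic enolate from the equatorial α face to avoid the 1,3-diaxial C10 methyl (4α-CH3, axial 4β-CO2Me), and the electron-rich silyl enol ether is inert.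

**Step 6**
Reactants: 11 methyl (1S,4aS,8aR)-5-[(tert-butyldimethylsilyl)oxy]-1,4a,6-trimethyl-1,2,3,4,4a,7,8,8a-octahydronaphthalene-1-carboxylate
Product: 13 [(1S,4aS,8aS)-5-[(tert-butyldimethylsilyl)oxy]-1,4a,6-trimethyl-1,2,3,4,4a,7,8,8a-octahydronaphthalen-1-yl]methyl acetate, via primary alcohol 12 (not isolated)
Conditions: LiAlH4, THF, 0 → 40 °C; then pyridine, Ac2O, DMAP (cat.), 0 °C → rt
Reagents that add atoms: acetic anhydride, CC(=O)OC(C)=O
Why: Hydride reduction of the hindered axial ester followed by acetylation of the aluminium alkoxide in the same flask; no stereocentre is touched (the 8a descriptor changes only through CIP ranking) and the silyl enol ether tolerates both reagents.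

**Step 7**
Reactants: 13 [(1S,4aS,8aS)-5-[(tert-butyldimethylsilyl)oxy]-1,4a,6-trimethyl-1,2,3,4,4a,7,8,8a-octahydronaphthalen-1-yl]methyl acetate
Product: 14 [(1S,4aS,8aS)-1,4a,6-trimethyl-5-[(trifluoromethylsulfonyl)oxy]-1,2,3,4,4a,7,8,8a-octahydronaphthalen-1-yl]methyl acetate
Conditions: CsF (3 equiv), PhNTf2 (1.5 equiv), DME, rt → 40 °C
Reagents that add atoms: N-phenylbis(trifluoromethanesulfonimide), O=S(=O)(N(c1ccccc1)S(=O)(=O)C(F)(F)F)C(F)(F)F
Why: Fluoride-induced cleavage of the silyl enol ether releases the regiodefined tetrasubstituted enolate, which PhNTf2 O-sulfonylates at once (enol triflate synthesis), and the acetate survives the mild medium.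

**Step 8**
Reactants: 15 4-bromobut-1-yne
Product: 17 methyl (2E)-5-bromo-3-methylpent-2-enoate, via alkenylalane 16 (not isolated)
Conditions: Me3Al (2 equiv), Cp2ZrCl2 (20 mol %), CH2Cl2, 0 °C → rt; then ClCO2Me, 0 °C → rt
Reagents that add atoms: trimethylaluminium, C[Al](C)C; methyl chloroformate, COC(=O)Cl
Why: Zirconium-catalysed syn-carboalumination of a terminal alkyne (Negishi carboalumination) places CH3 on the internal carbon cis to aluminium, and acylation of the alkenylalane goes with retention, which fixes the E geometry.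

**Step 9**
Reactants: 14 [(1S,4aS,8aS)-1,4a,6-trimethyl-5-[(trifluoromethylsulfonyl)oxy]-1,2,3,4,4a,7,8,8a-octahydronaphthalen-1-yl]methyl acetate; 17 methyl (2E)-5-bromo-3-methylpent-2-enoate
Product: 19 methyl (2E)-5-[(4aR,5S,8aS)-5-(acetoxymethyl)-2,5,8a-trimethyl-3,4,4a,5,6,7,8,8a-octahydronaphthalen-1-yl]-3-methylpent-2-enoate, via alkylzinc bromide 18 (not isolated)
Conditions: 17, Zn dust, LiCl, THF, 50 °C; then 14, Pd(OAc)2 (5 mol %), SPhos (10 mol %), THF/NMP, 50 °C
Reagents that add atoms: none
Why: Negishi sp3–sp2 cross-coupling; LiCl-assisted zinc insertion gives an ester-tolerant primary alkylzinc, and zerovalent palladium with a bulky biaryl phosphine joins it to the hindered enol triflate with retention of both double bonds and without touching any stereocentre.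

**Compound list**
1 | 2-methylcyclopentane-1,3-dione | CC1C(=O)CCC1=O | starting material
2 | acrolein | C=CC=O | starting material
3 | 3-(1-methyl-2,5-dioxocyclopentyl)propanal | O=CCCC1(C)C(=O)CCC1=O | intermediate
4 | methyl 2-(dimethoxyphosphoryl)-5-(1-methyl-2,5-dioxocyclopentyl)pent-2-enoate (E/Z mixture) | COC(=O)C(=CCCC1(C)C(=O)CCC1=O)P(=O)(OC)OC | intermediate
5 | methyl (7aS)-7a-methyl-1-oxo-2,3,5,6,7,7a-hexahydro-1H-indene-4-carboxylate | COC(=O)C1=C2CCC(=O)[C@@]2(C)CCC1 | intermediate
6 | N-ethyl-N-nitrosourea | CCN(N=O)C(N)=O | starting material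
7 | diazoethane (not isolated) | CC=[N+]=[N-] | intermediate
8 | methyl (4aS)-4a,6-dimethyl-5-oxo-2,3,4,4a,5,6,7,8-octahydronaphthalene-1-carboxylate (C6 epimers, not isolated) | COC(=O)C1=C2CCC(C)C(=O)[C@@]2(C)CCC1 | intermediate
9 | methyl (4aS)-5-[(tert-butyldimethylsilyl)oxy]-4a,6-dimethyl-2,3,4,4a,7,8-hexahydronaphthalene-1-carboxylate | COC(=O)C1=C2CCC(C)=C(O[Si](C)(C)C(C)(C)C)[C@@]2(C)CCC1 | intermediate
10 | lithium ester enolate of the (4aS,8aR) trans-decalin, 5α-H (not isolated) | CC(C)(C)[Si](C)(C)OC1=C(C)CC[C@H]2C(=C([O-])OC)CCC[C@]12C.[Li+] | intermediate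
11 | methyl (1S,4aS,8aR)-5-[(tert-butyldimethylsilyl)oxy]-1,4a,6-trimethyl-1,2,3,4,4a,7,8,8a-octahydronaphthalene-1-carboxylate | CC(C)(C)[Si](C)(C)OC1=C(C)CC[C@H]2[C@@](C)(C(=O)OC)CCC[C@]12C | intermediate
12 | [(1S,4aS,8aS)-5-[(tert-butyldimethylsilyl)oxy]-1,4a,6-trimethyl-1,2,3,4,4a,7,8,8a-octahydronaphthalen-1-yl]methanol (not isolated) | CC(C)(C)[Si](C)(C)OC1=C(C)CC[C@H]2[C@@](C)(CO)CCC[C@]12C | intermediate
13 | [(1S,4aS,8aS)-5-[(tert-butyldimethylsilyl)oxy]-1,4a,6-trimethyl-1,2,3,4,4a,7,8,8a-octahydronaphthalen-1-yl]methyl acetate | CC(C)(C)[Si](C)(C)OC1=C(C)CC[C@H]2[C@@](C)(COC(C)=O)CCC[C@]12C | intermediate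
14 | [(1S,4aS,8aS)-1,4a,6-trimethyl-5-[(trifluoromethylsulfonyl)oxy]-1,2,3,4,4a,7,8,8a-octahydronaphthalen-1-yl]methyl acetate | O=S(=O)(OC1=C(C)CC[C@H]2[C@@](C)(COC(C)=O)CCC[C@]12C)C(F)(F)F | intermediate
15 | 4-bromobut-1-yne | C#CCCBr | starting material
16 | [(1E)-4-bromo-2-methylbut-1-en-1-yl]dimethylalane (not isolated) | C[Al](C)/C=C(\C)CCBr | intermediate
17 | methyl (2E)-5-bromo-3-methylpent-2-enoate | COC(=O)/C=C(\C)CCBr | intermediate
18 | [(3E)-5-methoxy-3-methyl-5-oxopent-3-en-1-yl]zinc bromide (not isolated) | COC(=O)/C=C(\C)CC[Zn]Br | intermediate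
19 | methyl (2E)-5-[(4aR,5S,8aS)-5-(acetoxymethyl)-2,5,8a-trimethyl-3,4,4a,5,6,7,8,8a-octahydronaphthalen-1-yl]-3-methylpent-2-enoate (labdane 4S,5R,10S; 19-OAc axial) | COC(=O)/C=C(\C)CCC1=C(C)CC[C@H]2[C@@](C)(COC(C)=O)CCC[C@]12C | target

**Step count**
- Total steps: 9.
- Longest linear sequence: 8 (steps 1–7 and 9).

**Three steps most likely to fail**

**Step 3 (new reaction).**
- Risks: 1,2-reduction of a ketone by CuH; silyl transfer to the stabilised enolate followed by a racemic background HWE reaction; low ee.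
- The fallback uses known chemistry, sets out from 3 (so it also bypasses step 2) and comes back at 5.
- Aldehyde 3 reacts with methyl (triphenylphosphoranylidene)acetate in CH2Cl2 to give methyl (2E)-5-(1-methyl-2,5-dioxocyclopentyl)pent-2-enoate F1.
- The established enantioselective copper-hydride reductive aldol cyclisation of such enoate-diones (Cu(OAc)2·H2O, chiral ferrocenyl bisphosphine, PhSiH3, toluene) then gives the cis-fused ketol methyl (3aS,7aS)-3a-hydroxy-7a-methyl-1-oxooctahydro-1H-indene-4-carboxylate F2.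
- Dehydration with SOCl2/pyridine, followed by DBU to bring any deconjugated alkene into conjugation, delivers 5.

**Step 4 (ring expansion).**
- Risks: slow addition of a non-stabilised diazoalkane to the neopentyl ketone; epoxide formation; handling of diazoethane.
- The fallback sets out from 5 and comes back at 8, which is then silylated as in step 4. It replaces the direct CH–CH3 insertion by an acceptor-diazo homologation plus alkylation.
- Ethyl diazoacetate with BF3·OEt2 inserts CH(CO2Et) on the methylene side and gives 6-ethyl 1-methyl (4aS)-4a-methyl-5-oxo-2,3,4,4a,5,6,7,8-octahydronaphthalene-1,6-dicarboxylate F3.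
- K2CO3/MeI in acetone methylates C8 to 6-ethyl 1-methyl (4aS)-4a,6-dimethyl-5-oxo-2,3,4,4a,5,6,7,8-octahydronaphthalene-1,6-dicarboxylate F4.
- LiCl in wet DMSO at 150 °C removes only the β-keto ethoxycarbonyl group and gives 8.

**Step 9 (hindered coupling).**
- Risks: slow reaction at the tetrasubstituted triflate; β-hydride elimination; reduction of the triflate.
- The fallback sets out from 14 and comes back at 19. It moves the sp3–sp2 bond formation to an unhindered partner.
- Stille vinylation of 14 (tributyl(vinyl)stannane, Pd(PPh3)4, LiCl, THF, reflux) gives [(1S,4aS,8aR)-5-ethenyl-1,4a,6-trimethyl-1,2,3,4,4a,7,8,8a-octahydronaphthalen-1-yl]methyl acetate F5.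
- 9-BBN adds only to the terminal vinyl carbon and gives the B-alkyl-9-borabicyclo[3.3.1]nonane F6.
- F6 undergoes B-alkyl Suzuki coupling (PdCl2(dppf), K3PO4, DMF/THF/H2O, rt) with methyl (2E)-3-[(trifluoromethylsulfonyl)oxy]but-2-enoate F7, made from methyl acetoacetate with Tf2O and aqueous Me4NOH. The coupling goes with retention and gives 19.

**Further compounds**
F1 | step 3 | methyl (2E)-5-(1-methyl-2,5-dioxocyclopentyl)pent-2-enoate | COC(=O)/C=C/CCC1(C)C(=O)CCC1=O
F2 | step 3 | methyl (3aS,7aS)-3a-hydroxy-7a-methyl-1-oxooctahydro-1H-indene-4-carboxylate (C4 configuration immaterial) | COC(=O)C1CCC[C@]2(C)C(=O)CC[C@]12O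
F3 | step 4 | 6-ethyl 1-methyl (4aS)-4a-methyl-5-oxo-2,3,4,4a,5,6,7,8-octahydronaphthalene-1,6-dicarboxylate | COC(=O)C1=C2CCC(C(=O)OCC)C(=O)[C@@]2(C)CCC1
F4 | step 4 | 6-ethyl 1-methyl (4aS)-4a,6-dimethyl-5-oxo-2,3,4,4a,5,6,7,8-octahydronaphthalene-1,6-dicarboxylate | COC(=O)C1=C2CCC(C)(C(=O)OCC)C(=O)[C@@]2(C)CCC1
F5 | step 9 | [(1S,4aS,8aR)-5-ethenyl-1,4a,6-trimethyl-1,2,3,4,4a,7,8,8a-octahydronaphthalen-1-yl]methyl acetate | C=CC1=C(C)CC[C@H]2[C@@](C)(COC(C)=O)CCC[C@]12C
F6 | step 9 | B-alkyl-9-borabicyclo[3.3.1]nonane from F5 (boron on C12) | B1(C2CCCC1CCC2)CCC3=C(C)CC[C@H]4[C@@](C)(COC(C)=O)CCC[C@]34C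
F7 | step 9 | methyl (2E)-3-[(trifluoromethylsulfonyl)oxy]but-2-enoate | COC(=O)/C=C(\C)OS(=O)(=O)C(F)(F)F
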